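The easy step is counting: a complex with two exchanged has taken two incoming ligands, so finishing a flask costs two ligands per starting complex. For ash, the ligand charge over two times the complex charge is 1.25; we call this ratio the cover, E.

| flask | starting complex | incoming ligand | remark | time |
|---|---|---|---|---|
| south-west | 0.13 M | 0.80 M (in portions, 4) | run made earlier; portions every 80 min |  |
| south-east | 0.10 M | 0.80 M (in portions, 4) | run made earlier; portions every 80 min |  |
| alder | 0.20 M | 0.800 M (in portions, 4) | the portions of incoming ligand follow each other after 80 min, the first at the start | 20 h |
| elm | 0.20 M | 0.160 M (in portions, 4) | the portions of incoming ligand follow each other after 80 min, the first at the start | 20 h |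
| ash | 0.20 M | 0.500 M (in portions, 4) | the portions of incoming ligand follow each other after 80 min, the first at the start | 20 h |

- south-west (time / h: complex with two exchanged / %): 0.833: 2.7; 2.50: 14.7; 5.00: 48.7; 8.00: 75.3
- south-east (time / h: complex with two exchanged / %): 0.833: 1.8; 2.50: 14.5; 5.00: 50.9; 8.00: 76.2

(scatter of a reading: 0.5 percentage points)

- no earlier run changes the charge of incoming ligand; that part of a forecast is a guess

- which of these holds the largest part of the starting complex at the end of alder (starting complex / complex with two exchanged / complex with one exchanged)
- which of these holds the largest part of the starting complex at the end of elm (starting complex / complex with two exchanged / complex with one exchanged)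
- which of these holds the largest part of the starting complex at the end of ash (starting complex / complex with two exchanged / complex with one exchanged)
- amount of complex with two exchanged at the end of ash, in percent of the starting complex charged

The bench rule for ligand in excess is pseudo-first-order: with ligand roughly constant, what remains falls tenfold in a fixed decade time, τ. In the south-east run, E is 4.00. Reading what remains as the part not yet doubly exchanged, it falls from 49.1% at 5.00 h to 23.8% at 8.00 h, which gives a reading of τ = 9.54 h.

The rule's border shows in 1/E, the share of the ligand charge that completion uses: 25.0% in south-east, but 80.0% in ash, so ligand is not constant in ash. Elm has E = 0.400, so ligand is the limiting reagent there and the doubly exchanged complex cannot pass 40.0%. Which other species leads in elm depends on which exchange is faster, and we do not read that firmly from these runs. Alder, with E = 2.00, and ash should both end doubly exchanged.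

For ash we repair the rule with the midpoint ligand, charge minus complex charge: 0.300 M against 0.700 M in south-east. That stretches τ to 22.3 h. The 16.0 h after the last portion then leave 19.1%, so we expect about 80.9% doubly exchanged, ignoring what reacts while portions go in.

The forecast names complex with two exchanged for alder, complex with two exchanged for ash and complex with one exchanged for elm, reasoning that “the first step is much faster”. For ash it gives 75% (range 62% to 86%), lower than our figure.

    starting complex + incoming ligand → leaving ligand + complex with one exchanged (k = 0.00640 L mol⁻¹ min⁻¹)
    complex with one exchanged + incoming ligand → leaving ligand + complex with two exchanged (k = 0.0570 L mol⁻¹ min⁻¹)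
    complex with one exchanged → decomposed reagent (k = 2.70 × 10⁻⁴ min⁻¹)

Alder ends with 95.4% as complex with two exchanged, ash with 80.5% as complex with two exchanged, and elm with 61.6% as starting complex. In ash, the half-life of the complex with one exchanged by the second exchange, with ligand taken at its whole charge, is 0.41 h, far shorter than the 5.2 h of starting complex by the first exchange at 5.51 h. At 5.51 h the first exchange uses ligand at 0.91 of the rate of the second, and the complex with one exchanged, an intermediate, ends at 1.97%, less than the 16.0% of starting complex. Ash's E leaves 20.0% of its ligand by count, and at 200 h it holds 20.8%. The neighbour flask with 0.80 M of starting complex has E = 0.312 and ends with 26.9% doubly exchanged.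

The numbers in the tables were generated by integration on assumed constants; the scatter is artificial.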